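The flavanone is cut across ring C at O1–C2 and C3–C4. The feature exploited is a heterodiene hidden in rings A and C. Once C4 is a cationic, methoxy-bearing carbon, the chain C4=C4a–C8a=O1 is an electron-poor four-atom partner, and ring B with C2 and C3 is simply 3,4-dimethoxystyrene. A single chiral-acid-catalysed hetero-[4+2] at the flavan oxidation level forms both bonds, closes the pyran ring and sets C2. The sacrificial C4 centre is oxidised to the ketone afterwards. The precursor is a fully substituted salicylaldehyde, 3-(benzyloxy)-2-hydroxy-4,5,6-trimethoxybenzaldehyde. It is made in four steps from 3,4,5-trimethoxyphenol by two directed lithiations, one on each side of a single MOM ether.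

Key step: step 5

Assumption: the sense of induction of the chiral acid cannot be predicted for this substrate class. The (R)-catalyst is written, and its antipode is used if the 2R series results.

Step 1
Reactants: 1 3,4,5-trimethoxyphenol
Product: 2 5-(methoxymethoxy)-1,2,3-trimethoxybenzene
Conditions: NaH, THF, 0 °C; MOMCl, 0 °C → rt
Reagents that add atoms: chloromethyl methyl ether (MOMCl), COCCl
Why: Williamson-type O-alkylation of the sodium phenoxide should be clean, and the MOM acetal masks the future O1 while serving as the directing group for steps 2 and 4.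

Step 2
Reactants: 2 5-(methoxymethoxy)-1,2,3-trimethoxybenzene
Product: 5 6-(methoxymethoxy)-2,3,4-trimethoxyphenol, via aryllithium 3 (not isolated), via dimethyl arylboronate 4 (not isolated)
Conditions: n-BuLi, THF, 0 °C; B(OMe)3, −78 °C → rt; AcOH, 30% H2O2, 0 °C → rt
Reagents that add atoms: hydrogen peroxide, OO (the new oxygen); n-BuLi, [Li]CCCC, and trimethyl borate, COB(OC)OC (their atoms appear only in 3 and 4)
Why: Directed ortho-metalation occurs between OMOM and OMe, where the two candidate sites are equivalent by symmetry, and borate quench with peroxide oxidation (1,2-aryl shift from boron to oxygen) installs the future 8-oxygen.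

Step 3
Reactants: 5 6-(methoxymethoxy)-2,3,4-trimethoxyphenol
Product: 6 2-(benzyloxy)-3,4,5-trimethoxy-1-(methoxymethoxy)benzene
Conditions: BnBr, K2CO3, DMF, 50 °C
Reagents that add atoms: benzyl bromide, BrCc1ccccc1
Why: In this Williamson etherification only one hydroxyl is free, so the benzyl group can only end up on the newly introduced oxygen.

Step 4
Reactants: 6 2-(benzyloxy)-3,4,5-trimethoxy-1-(methoxymethoxy)benzene
Product: 9 3-(benzyloxy)-2-hydroxy-4,5,6-trimethoxybenzaldehyde, via aryllithium 7 (not isolated), via MOM-protected aldehyde 8 (not isolated)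
Conditions: n-BuLi, THF, −20 → 0 °C; DMF, −78 → 0 °C; then 3 M aq. HCl, 45 °C
Reagents that add atoms: N,N-dimethylformamide, CN(C)C=O; n-BuLi, [Li]CCCC (lithium appears only in 7)
Why: A second directed ortho-metalation at the last ring C–H, again flanked by OMOM and OMe, is followed by DMF formylation, and the acidic quench collapses the hemiaminal and hydrolyses the MOM acetal ortho to the new carbonyl in the same flask.

Step 5
Reactants: 9 3-(benzyloxy)-2-hydroxy-4,5,6-trimethoxybenzaldehyde; 10 3,4-dimethoxystyrene; 11 trimethyl orthoformate
Product: 14 (2S,4S)-8-(benzyloxy)-2-(3,4-dimethoxyphenyl)-4,5,6,7-tetramethoxychroman (2,4-cis), via dimethyl acetal 12 (not isolated), via methoxy-oxocarbenium ion 13 (not isolated)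
Conditions: 11 (1.5 equiv), (R)-3,3'-bis(2,4,6-triisopropylphenyl)-1,1'-binaphthalene-2,2'-diyl N-triflylphosphoramide (10 mol%), 5 Å MS, toluene, rt, 1 h; then −40 °C, slow addition of 10 (1.5 equiv)
Reagents that add atoms: trimethyl orthoformate (11), COC(OC)OC
Why: Proposed new method: acetal exchange with 11 turns 9 into 12, the acid expels methanol to give cation 13 (an O-protonated 4-methoxy o-quinone methide) as a contact ion pair whose phenolic O–H is hydrogen-bonded to the chiral phosphoramide anion, the CH2 terminus of 10 bonds to C4, and O1 captures the 3,4-dimethoxybenzylic charge that builds up at C2. The closest known reaction types are the racemic acid-catalysed chroman synthesis from salicylaldehydes, orthoformates and alkenes and the chiral N-triflylphosphoramide-catalysed [4+2] addition of styrenes to o-quinone methides released from o-hydroxybenzyl alcohols; enantiocontrol over a 4-alkoxy cation is the untested part. Ring C closes by an inverse-electron-demand hetero-[4+2] (C4=C4a–C8a=O1 plus C3=C2), which in its stepwise limit is a Prins-type addition followed by 6-exo-trig ring closure, since the C2=C1' bond of the quinoid cation lies outside the new ring. C4 is set by the face of 13 that the anion leaves open, and C2 by the closure itself, where the same anion accepts the phenol proton and a half-chair with pseudo-equatorial aryl and methoxy groups relays C4 to C2 and gives the 2,4-cis isomer. Regiochemistry (aryl on C2) is secured by the polarity of 10, chemoselectivity by ring A having no free C–H for Friedel–Crafts attack, and the catalyst's grip by the single phenol O–H set in a pocket between C4 and the 8-benzyloxy group. Only C2 has to last, so a trans isomer is separated and pooled only after its C2 centre has been shown to be S, while low temperature, slow addition of 10 and methanol-binding sieves hold back styrene oligomerisation and acid-induced C2–O1 ionisation.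

Step 6
Reactants: 14 (2S,4S)-8-(benzyloxy)-2-(3,4-dimethoxyphenyl)-4,5,6,7-tetramethoxychroman
Product: 15 (2S)-8-(benzyloxy)-2-(3,4-dimethoxyphenyl)-5,6,7-trimethoxychroman-4-ol (C4 epimers, C2 defined)
Conditions: p-TsOH·H2O (10 mol%), THF/H2O 3:1, rt
Reagents that add atoms: water, O
Why: In this SN1 solvolysis, loss of methanol from C4 gives a benzylic cation stabilised by O1 and the 5- and 7-methoxy groups, the large excess of water traps it, C2 is not involved, and the C4 epimer mixture is of no consequence.

Step 7
Reactants: 15 (2S)-8-(benzyloxy)-2-(3,4-dimethoxyphenyl)-5,6,7-trimethoxychroman-4-ol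
Product: 16 (2S)-8-(benzyloxy)-2-(3,4-dimethoxyphenyl)-5,6,7-trimethoxychroman-4-one
Conditions: Dess–Martin periodinane, NaHCO3, CH2Cl2, 0 °C → rt
Reagents that add atoms: none
Why: Dess–Martin oxidation of the secondary benzylic alcohol under buffered, non-basic conditions converges both C4 epimers on one ketone and avoids the base-induced retro-oxa-Michael opening that would racemise C2.

Step 8
Reactants: 16 (2S)-8-(benzyloxy)-2-(3,4-dimethoxyphenyl)-5,6,7-trimethoxychroman-4-one
Product: 17 (2S)-2-(3,4-dimethoxyphenyl)-8-hydroxy-5,6,7-trimethoxychroman-4-one (target)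
Conditions: H2 (1 atm), 10% Pd/C, EtOAc, rt
Reagents that add atoms: none
Why: Catalytic hydrogenolysis of the aryl benzyl ether under neutral conditions should be much faster than reduction of the electron-rich aryl ketone or cleavage of the cyclic C2–O1 bond, and it cannot epimerise C2.

Compound list
1 | 3,4,5-trimethoxyphenol | COc1cc(O)cc(OC)c1OC | starting material
2 | 5-(methoxymethoxy)-1,2,3-trimethoxybenzene | COCOc1cc(OC)c(OC)c(OC)c1 | intermediate
3 | [2,3,4-trimethoxy-6-(methoxymethoxy)phenyl]lithium (not isolated) | [Li]c1c(OCOC)cc(OC)c(OC)c1OC | intermediate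
4 | dimethyl [2,3,4-trimethoxy-6-(methoxymethoxy)phenyl]boronate (not isolated) | COB(OC)c1c(OCOC)cc(OC)c(OC)c1OC | intermediate
5 | 6-(methoxymethoxy)-2,3,4-trimethoxyphenol | Oc1c(OCOC)cc(OC)c(OC)c1OC | intermediate
6 | 2-(benzyloxy)-3,4,5-trimethoxy-1-(methoxymethoxy)benzene | COCOc1cc(OC)c(OC)c(OC)c1OCc1ccccc1 | intermediate
7 | [3-(benzyloxy)-4,5,6-trimethoxy-2-(methoxymethoxy)phenyl]lithium (not isolated) | [Li]c1c(OCOC)c(OCc2ccccc2)c(OC)c(OC)c1OC | intermediate
8 | 3-(benzyloxy)-4,5,6-trimethoxy-2-(methoxymethoxy)benzaldehyde (not isolated) | O=Cc1c(OCOC)c(OCc2ccccc2)c(OC)c(OC)c1OC | intermediate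
9 | 3-(benzyloxy)-2-hydroxy-4,5,6-trimethoxybenzaldehyde | O=Cc1c(O)c(OCc2ccccc2)c(OC)c(OC)c1OC | intermediate
10 | 3,4-dimethoxystyrene | C=Cc1ccc(OC)c(OC)c1 | starting material
11 | trimethyl orthoformate | COC(OC)OC | starting material
12 | 2-(benzyloxy)-6-(dimethoxymethyl)-3,4,5-trimethoxyphenol (not isolated) | COC(OC)c1c(O)c(OCc2ccccc2)c(OC)c(OC)c1OC | intermediate
13 | [3-(benzyloxy)-2-hydroxy-4,5,6-trimethoxybenzylidene](methyl)oxonium, paired with the catalyst anion (not isolated) | C[O+]=Cc1c(O)c(OCc2ccccc2)c(OC)c(OC)c1OC | intermediate
14 | (2S,4S)-8-(benzyloxy)-2-(3,4-dimethoxyphenyl)-4,5,6,7-tetramethoxychroman (2,4-cis) | COc1ccc([C@@H]2C[C@H](OC)c3c(c(OCc4ccccc4)c(OC)c(OC)c3OC)O2)cc1OC | intermediate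
15 | (2S)-8-(benzyloxy)-2-(3,4-dimethoxyphenyl)-5,6,7-trimethoxychroman-4-ol (C4 epimers) | COc1ccc([C@@H]2CC(O)c3c(c(OCc4ccccc4)c(OC)c(OC)c3OC)O2)cc1OC | intermediate
16 | (2S)-8-(benzyloxy)-2-(3,4-dimethoxyphenyl)-5,6,7-trimethoxychroman-4-one | COc1ccc([C@@H]2CC(=O)c3c(c(OCc4ccccc4)c(OC)c(OC)c3OC)O2)cc1OC | intermediate
17 | (2S)-2-(3,4-dimethoxyphenyl)-8-hydroxy-5,6,7-trimethoxychroman-4-one | COc1ccc([C@@H]2CC(=O)c3c(c(O)c(OC)c(OC)c3OC)O2)cc1OC | target

Total step count: 8. Longest linear sequence: 8 steps (1 → 17). Compounds 10 and 11 enter as purchased.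

Steps most likely to fail

Step 5. Facial discrimination within the ion pair may be poor, the relay from C4 to C2 may be lost in a fully stepwise closure, or the styrene may oligomerise cationically. The fallback gives up enantiocontrol in the ring-forming event and resolves at the ketone stage with known chemistry.
- It sets out from 9, with 10 and 11. The known racemic three-component reaction (Sc(OTf)3, CH2Cl2, 0 °C) should give the racemic cis-chroman F1.
- The conditions of steps 6 and 7 then lead to the racemic flavan-4-ol F2 and the racemic 8-O-benzylflavanone F3.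
- Kinetic resolution by asymmetric transfer hydrogenation is an established route to enantioenriched flavanones (RuCl(p-cymene)[(R,R)-TsDPEN], HCO2H/Et3N, EtOAc, rt). It is expected to reduce the 2R ketone to the (2R,4R)-cis-flavan-4-ol F4, which is removed by chromatography.
- The 2S ketone is left untouched, and the route is rejoined at 16.

Step 6. The C4 cation may lose a C3 proton and eliminate instead of being hydrated, or acid-induced reversible opening of ring C may erode the configuration at C2. The fallback avoids Brønsted-acid ionisation and changes the oxidation state directly.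
- It sets out from 14, which is treated with DDQ in CH2Cl2/pH 7 buffer at 0 °C.
- Hydride abstraction from C4–H of the electron-rich benzylic methyl ether, capture by water and loss of methanol should give the ketone in one operation.
- Compound 15 is bypassed and the route is rejoined at 16. No compound outside the list is made (F0).

Step 4. Deprotonation at the benzylic CH2 of the benzyl ether, followed by Wittig rearrangement, may compete with ring lithiation, or the MOM cleavage in the quench may be incomplete. The fallback replaces carbanion chemistry with a phenoxide-directed electrophilic formylation.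
- It sets out from 6. The MOM group is removed (cat. HCl, MeOH, 50 °C) to give 2-(benzyloxy)-3,4,5-trimethoxyphenol F5.
- Casnati–Skattebøl ortho-formylation (MgCl2, Et3N, paraformaldehyde, MeCN, reflux) places the aldehyde at the only free position, ortho to the phenol.
- The route is rejoined at 9.

Further compounds
F1 | step 5 | racemic 2,4-cis-8-(benzyloxy)-2-(3,4-dimethoxyphenyl)-4,5,6,7-tetramethoxychroman | COc1ccc(C2CC(OC)c3c(c(OCc4ccccc4)c(OC)c(OC)c3OC)O2)cc1OC
F2 | step 5 | racemic 8-(benzyloxy)-2-(3,4-dimethoxyphenyl)-5,6,7-trimethoxychroman-4-ol | COc1ccc(C2CC(O)c3c(c(OCc4ccccc4)c(OC)c(OC)c3OC)O2)cc1OC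
F3 | step 5 | racemic 8-(benzyloxy)-2-(3,4-dimethoxyphenyl)-5,6,7-trimethoxychroman-4-one | COc1ccc(C2CC(=O)c3c(c(OCc4ccccc4)c(OC)c(OC)c3OC)O2)cc1OC
F4 | step 5 | (2R,4R)-8-(benzyloxy)-2-(3,4-dimethoxyphenyl)-5,6,7-trimethoxychroman-4-ol (2,4-cis) | COc1ccc([C@H]2C[C@@H](O)c3c(c(OCc4ccccc4)c(OC)c(OC)c3OC)O2)cc1OC
F0 | step 6 | none | none
F5 | step 4 | 2-(benzyloxy)-3,4,5-trimethoxyphenol | COc1cc(O)c(OCc2ccccc2)c(OC)c1OC
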